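**Assumptions (one line):** prostanoid numbering is used (C1 = ester carbon … C20); the SMILES corresponds to (5S,6R,7R,8R,12S), i.e. an all-syn 5,6,7-triacetate, an anti C7/C8 aldol relationship, and C12-OH cis to the C8 side chain; glycol, boron, silyl and acetyl donors are treated as reagents.

## Retrosynthetic overview

1. The all-syn triacetate is unmasked last from a cis-5,6-epoxide: the C7 acetate opens the epoxide at C6 with inversion through an acetoxonium ion, then peracetylation.
2. C7–C8 is made by an anti-selective lithium-enolate aldol between a 2-chloro-4-silyloxycyclopentenone (C8–C20) and a cis-epoxy aldehyde (C1–C7); Felkin addition, the E-enolate and the ring face all favour the same isomer.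
3. C12–C13 and the C12 carbinol stereocentre come from a Cu-catalysed enantioselective coupling of cyclopent-4-ene-1,3-dione mono-ketal with a 1-pentylallenylboronate (C13–C20, from hept-1-yne); Lindlar reduction, unmasking and α-chlorination follow.
4. The epoxy aldehyde comes from hex-5-ynoic acid and formaldehyde via the Z-allylic alcohol and Sharpless epoxidation.
5. Rings: the cyclopentene is bought intact. Only auxiliary rings are formed (spiro-ketal, two oxiranes, transient dioxolanylium/orthoester), and all are opened before the end.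

## Route

### Branch A – ω-chain boron reagent

**Step 1**
Reactants: 1, hept-1-yne
Product: 2, methyl oct-2-yn-1-yl carbonate
Conditions: n-BuLi, THF, −78 °C; (CH2O)n, −78 °C → rt; then ClCO2Me, 0 °C
Reagents that add atoms: paraformaldehyde (C=O); methyl chloroformate (COC(=O)Cl)
Why: Acetylide hydroxymethylation followed by in situ O-acylation of the lithium propargyl alkoxide; no stereocentre.

**Step 2**
Reactants: 2, methyl oct-2-yn-1-yl carbonate
Product: 3, 4,4,5,5-tetramethyl-2-(octa-1,2-dien-3-yl)-1,3,2-dioxaborolane
Conditions: B2pin2, CuCl (5 mol%), Xantphos (5 mol%), KOt-Bu (10 mol%), THF, rt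
Reagents that add atoms: bis(pinacolato)diboron (CC1(C)OB(OC1(C)C)B2OC(C)(C)C(C)(C)O2)
Why: Cu-catalysed SN2′ borylation of a propargylic carbonate (borylcupration then β-elimination) puts boron on the pentyl-bearing carbon and gives the 1-alkylallenylboronate.

### Ring fragment (C8–C20)

**Step 3**
Reactants: 4, cyclopent-4-ene-1,3-dione
Product: 5, 1,4-dioxaspiro[4.4]non-6-en-8-one
Conditions: (TMSOCH2)2 (1.0 equiv), TMSOTf (2 mol%), CH2Cl2, −78 → −20 °C; pyridine quench
Reagents that add atoms: 1,2-bis(trimethylsilyloxy)ethane (C[Si](C)(C)OCCO[Si](C)(C)C)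
Why: Noyori ketalisation; the two carbonyls are equivalent, and after the first ketalisation the remaining carbonyl is a less electrophilic simple enone, so the reaction stops at the mono-ketal.

**Step 4 (key step)**
Reactants: 5, 1,4-dioxaspiro[4.4]non-6-en-8-one; 3, 1-pentylallenyl-Bpin (1.3 equiv)
Product: 6, (8S)-8-(oct-2-yn-1-yl)-1,4-dioxaspiro[4.4]non-6-en-8-ol
Conditions: Cu(O2C-i-Pr)2 (5 mol%), BINAP (7 mol%; antipode chosen empirically to give 8S), LiOt-Bu (10 mol%), THF, −40 °C; aq. NH4Cl
Reagents that add atoms: none (Bpin is lost on work-up)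
Why: Proposed new method: Cu(I)–bisphosphine-catalysed enantioselective 1,2-propargylation of a cross-conjugated cyclic enone with a 1-alkylallenylboronate – alkoxide-assisted B→Cu transmetallation gives the 1-pentylallenyl–copper species, which delivers its unsubstituted CH2 terminus to C=O through a closed six-membered SE2′ transition state (hence the 2-octynyl rather than allenyl product, and 1,2- rather than 1,4-addition), while the chiral ligand distinguishes the flat CH=CH flank from the CH2–C(spiro-ketal) flank to set C12 (S) and Cu–alkoxide/boronate exchange turns the cycle over; the closest known reaction type is Cu–bisphosphine-catalysed enantioselective propargylation of acyclic aryl/alkyl ketones with allenyl- or silylpropargyl-boronates.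

**Step 5**
Reactants: 6
Product: 7, (8S)-8-[(2Z)-oct-2-en-1-yl]-1,4-dioxaspiro[4.4]non-6-en-8-ol
Conditions: H2 (1 atm), Lindlar catalyst, quinoline, EtOAc, rt
Reagents that add atoms: none (H2 only)
Why: Lindlar syn-semihydrogenation gives the 14Z alkene; the ring alkene and ketal are inert and no enone or C–Cl bond is present yet.

**Step 6**
Reactants: 7
Product: 8, (4S)-4-hydroxy-4-[(2Z)-oct-2-en-1-yl]cyclopent-2-en-1-one
Conditions: PPTS (0.2 equiv), acetone–H2O (9:1), 40 °C
Reagents that add atoms: water (O)
Why: Mild hydrolysis of an allylic ketal; ionisation of the tertiary allylic alcohol is disfavoured because the resulting cation would sit next to the ketal (then carbonyl) carbon, so C12 is untouched.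

**Step 7**
Reactants: 8
Product: 9, (4S)-4-hydroxy-4-[(2Z)-oct-2-en-1-yl]-6-oxabicyclo[3.1.0]hexan-2-one (epoxide diastereomers; these centres are destroyed in step 8)
Conditions: 30% H2O2, NaOH (0.2 equiv), MeOH, −10 → 0 °C
Reagents that add atoms: hydrogen peroxide (OO)
Why: Weitz–Scheffer nucleophilic epoxidation attacks only the electron-poor enone; the isolated Z-alkene is untouched.

**Step 8**
Reactants: 9
Product: 10, (4S)-2-chloro-4-hydroxy-4-[(2Z)-oct-2-en-1-yl]cyclopent-2-en-1-one
Conditions: HCl (4 M in dioxane), THF, 0 °C → rt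
Reagents that add atoms: hydrogen chloride (Cl)
Why: Chloride opens the α,β-epoxy ketone at the α-carbon (SN2 next to C=O; the β-carbon is neopentyl-like), and the β-hydroxy-α-chloro ketone dehydrates through its enol to the α-chloro enone, placing Cl at C10.

**Step 9**
Reactants: 10
Product: 11, (4S)-2-chloro-4-[(2Z)-oct-2-en-1-yl]-4-(trimethylsilyloxy)cyclopent-2-en-1-one
Conditions: TMSCl, imidazole, DMF, rt
Reagents that add atoms: chlorotrimethylsilane (C[Si](C)(C)Cl)
Why: Silylation masks the tertiary OH for enolate formation and for the Lewis-acid step, and comes off under mild acid.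

### Branch B – C1–C7 epoxy aldehyde

**Step 10**
Reactants: 12, hex-5-ynoic acid
Product: 13, 7-hydroxyhept-5-ynoic acid
Conditions: n-BuLi (2.2 equiv), THF–DMPU, −78 → 0 °C; (CH2O)n, rt; H3O+
Reagents that add atoms: paraformaldehyde (C=O)
Why: The carboxylate/acetylide dianion reacts with formaldehyde only at the acetylide carbon.

**Step 11**
Reactants: 13
Product: 14, methyl 7-hydroxyhept-5-ynoate
Conditions: MeOH, H2SO4 (cat.), rt
Reagents that add atoms: methanol (CO)
Why: Fischer esterification.

**Step 12**
Reactants: 14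
Product: 15, methyl (5Z)-7-hydroxyhept-5-enoate
Conditions: H2 (1 atm), Lindlar catalyst, quinoline, EtOAc, rt
Reagents that add atoms: none (H2 only)
Why: Lindlar syn-semihydrogenation gives the Z-allylic alcohol needed for a cis-epoxide.

**Step 13**
Reactants: 15
Product: 16, methyl 4-[(2S,3R)-3-(hydroxymethyl)oxiran-2-yl]butanoate (cis; prostanoid 5S,6R)
Conditions: Ti(Oi-Pr)4, D-(−)-diethyl tartrate, t-BuOOH, 4 Å MS, CH2Cl2, −20 °C
Reagents that add atoms: tert-butyl hydroperoxide (CC(C)(C)OO)
Why: Sharpless asymmetric epoxidation; the D-(−)-tartrate catalyst gives the (2R,3S)-2,3-epoxy alcohol from a Z-allylic alcohol (typically 85–92% ee; the minor enantiomer is removed later as a diastereomer).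

**Step 14**
Reactants: 16
Product: 17, methyl 4-[(2S,3S)-3-formyloxiran-2-yl]butanoate (cis; prostanoid 5S,6S)
Conditions: Dess–Martin periodinane, NaHCO3, CH2Cl2, 0 °C → rt; used crude
Reagents that add atoms: none
Why: Buffered, non-basic oxidation avoids epimerisation at C6; the descriptor change at C6 is only a CIP priority switch.

### Fragment union and end game

**Step 15**
Reactants: 11; 17
Product: 18, methyl 4-[(2S,3S)-3-{(R)-acetoxy[(1R,5S)-3-chloro-5-[(2Z)-oct-2-en-1-yl]-2-oxo-5-(trimethylsilyloxy)cyclopent-3-en-1-yl]methyl}oxiran-2-yl]butanoate (prostanoid 5S,6S,7R,8R,12S)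
Conditions: 11, LDA, THF, −78 °C; 17, −78 °C; then Ac2O, −78 → −40 °C; NH4Cl
Reagents that add atoms: acetic anhydride (CC(=O)OC(C)=O)
Why: Kinetic α′-lithium enolate aldol (C12 is quaternary, so C8 is the only enolisable site) through a Zimmerman–Traxler chair: the cyclic E-enolate gives the C7/C8 anti adduct, the aldehyde reacts on its Felkin–Anh face (anti to the epoxide C–O; strongly favoured for cis-epoxy aldehydes) to give 7R, and the electrophile enters C8 anti to the larger C12–CH2 substituent (syn to the smaller OSiMe3) to give 8R; all three preferences converge on one isomer, and in situ acetylation prevents retro-aldol and Payne rearrangement and installs the participating group.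

**Step 16**
Reactants: 18
Product: 19, methyl (5S,6R,7R)-6-acetoxy-7-[(1R,5S)-3-chloro-5-hydroxy-5-[(2Z)-oct-2-en-1-yl]-2-oxocyclopent-3-en-1-yl]-5,7-dihydroxyheptanoate, with its 5-O- and 7-O-acetyl regioisomers (used crude)
Conditions: BF3·OEt2, CH2Cl2, −78 → −30 °C; then AcOH–THF–H2O (3:1:1), rt
Reagents that add atoms: water (O)
Why: Epoxy ester–acyloxonium (orthoester) rearrangement: the C7 acetate carbonyl opens the activated epoxide 5-exo at C6 with inversion (6S → 6R, making 6,7 and 5,6 both syn) while C5–O is retained; aqueous acid hydrolyses the dioxolanylium/orthoester with retention and removes the TMS ether, and acetyl scrambling is irrelevant because all three oxygens are acetylated next.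

**Step 17**
Reactants: 19
Product: 20, punaglandin 2, methyl (5S,6R,7R)-5,6,7-triacetoxy-7-[(1R,5S)-3-chloro-5-hydroxy-5-[(2Z)-oct-2-en-1-yl]-2-oxocyclopent-3-en-1-yl]heptanoate
Conditions: Ac2O, pyridine, CH2Cl2, 0 °C → rt (no DMAP)
Reagents that add atoms: acetic anhydride (CC(=O)OC(C)=O)
Why: Only the secondary hydroxyls are acetylated; the hindered tertiary C12-OH does not react without DMAP, and the mild base limits β-elimination of the C7 acetate.

## Compound list

1 | hept-1-yne | CCCCCC#C | starting material
2 | methyl oct-2-yn-1-yl carbonate | CCCCCC#CCOC(=O)OC | intermediate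
3 | 4,4,5,5-tetramethyl-2-(octa-1,2-dien-3-yl)-1,3,2-dioxaborolane | C=C=C(CCCCC)B1OC(C)(C)C(C)(C)O1 | intermediate
4 | cyclopent-4-ene-1,3-dione | O=C1CC(=O)C=C1 | starting material
5 | 1,4-dioxaspiro[4.4]non-6-en-8-one | O=C1C=CC2(OCCO2)C1 | intermediate
6 | (8S)-8-(oct-2-yn-1-yl)-1,4-dioxaspiro[4.4]non-6-en-8-ol | CCCCCC#CC[C@@]1(O)C=CC2(OCCO2)C1 | intermediate
7 | (8S)-8-[(2Z)-oct-2-en-1-yl]-1,4-dioxaspiro[4.4]non-6-en-8-ol | CCCCC/C=C\C[C@@]1(O)C=CC2(OCCO2)C1 | intermediate
8 | (4S)-4-hydroxy-4-[(2Z)-oct-2-en-1-yl]cyclopent-2-en-1-one | CCCCC/C=C\C[C@@]1(O)C=CC(=O)C1 | intermediate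
9 | (4S)-4-hydroxy-4-[(2Z)-oct-2-en-1-yl]-6-oxabicyclo[3.1.0]hexan-2-one (epoxide diastereomers) | CCCCC/C=C\C[C@@]1(O)C2OC2C(=O)C1 | intermediate
10 | (4S)-2-chloro-4-hydroxy-4-[(2Z)-oct-2-en-1-yl]cyclopent-2-en-1-one | CCCCC/C=C\C[C@@]1(O)C=C(Cl)C(=O)C1 | intermediate
11 | (4S)-2-chloro-4-[(2Z)-oct-2-en-1-yl]-4-(trimethylsilyloxy)cyclopent-2-en-1-one | CCCCC/C=C\C[C@@]1(O[Si](C)(C)C)C=C(Cl)C(=O)C1 | intermediate
12 | hex-5-ynoic acid | C#CCCCC(=O)O | starting material
13 | 7-hydroxyhept-5-ynoic acid | OCC#CCCCC(=O)O | intermediate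
14 | methyl 7-hydroxyhept-5-ynoate | OCC#CCCCC(=O)OC | intermediate
15 | methyl (5Z)-7-hydroxyhept-5-enoate | OC/C=C\CCCC(=O)OC | intermediate
16 | methyl 4-[(2S,3R)-3-(hydroxymethyl)oxiran-2-yl]butanoate | OC[C@H]1O[C@H]1CCCC(=O)OC | intermediate
17 | methyl 4-[(2S,3S)-3-formyloxiran-2-yl]butanoate | O=C[C@H]1O[C@H]1CCCC(=O)OC | intermediate
18 | methyl 4-[(2S,3S)-3-{(R)-acetoxy[(1R,5S)-3-chloro-5-[(2Z)-oct-2-en-1-yl]-2-oxo-5-(trimethylsilyloxy)cyclopent-3-en-1-yl]methyl}oxiran-2-yl]butanoate | CCCCC/C=C\C[C@@]1(O[Si](C)(C)C)C=C(Cl)C(=O)[C@@H]1[C@@H](OC(C)=O)[C@H]2O[C@H]2CCCC(=O)OC | intermediate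
19 | methyl (5S,6R,7R)-6-acetoxy-7-[(1R,5S)-3-chloro-5-hydroxy-5-[(2Z)-oct-2-en-1-yl]-2-oxocyclopent-3-en-1-yl]-5,7-dihydroxyheptanoate (representative of the mono-acetate mixture) | CCCCC/C=C\C[C@@]1(O)C=C(Cl)C(=O)[C@@H]1[C@@H](O)[C@H](OC(C)=O)[C@H](CCCC(=O)OC)O | intermediate
20 | punaglandin 2, methyl (5S,6R,7R)-5,6,7-triacetoxy-7-[(1R,5S)-3-chloro-5-hydroxy-5-[(2Z)-oct-2-en-1-yl]-2-oxocyclopent-3-en-1-yl]heptanoate | CCCCC/C=C\C[C@@]1(O)C=C(Cl)C(=O)[C@@H]1[C@@H](OC(C)=O)[C@H](OC(C)=O)[C@H](CCCC(=O)OC)OC(C)=O | target

## Summary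

**Total steps:** 17 (branch A: 2; ring: 7; branch B: 5; union and end game: 3).
**Longest linear sequence:** 11 (steps 1, 2, 4–9, 15–17).

**Three steps most likely to fail, with fallbacks**

1. **Step 4 (proposed new Cu-catalysed enantioselective propargylation).** Risks are insufficient ee on a cyclic enone, allenyl- versus propargyl-carbinol regiochemistry with the 1-alkylallenyl reagent, and base-induced β-elimination of the ketal. Fallback (known chemistry, substrate control instead of catalyst control): add propargylmagnesium bromide to (R)-4-(tert-butyldimethylsilyloxy)cyclopent-2-enone anti to the OTBS group; C-pentylate the alkyne (n-BuLi 2 equiv, 1-iodopentane, THF/DMPU); then TBAF and MnO2 oxidation of the secondary allylic alcohol erase the relay stereocentre and give the alkyne analogue of 8; Lindlar reduction rejoins the route at 8.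

2. **Step 15 (aldol setting C7 and C8).** Risks are the C8 facial bias (OSiMe3 versus CH2R), enolate β-elimination of silanolate, and epimerisation of the cis-epoxy aldehyde. Fallback (internal delivery instead of steric control): run the aldol on the unprotected dianion of 10 (2.1 equiv LDA), so the C12 lithium alkoxide bridges to the enolate and delivers the aldehyde to its own face; isolate the aldol, acetylate C7-OH selectively (Ac2O/pyridine), then silylate C12-OH before step 16.

3. **Step 16 (acetoxonium-relayed epoxide opening).** Risks are competing 6-exo participation of the C1 methyl ester at C5, Lewis-acid elimination of the β-acetoxy ketone, and δ-lactonisation of the free 5-OH before acetylation. Fallback (drop the epoxide relay): install the C5/C6 oxygens before coupling by Sharpless asymmetric dihydroxylation of an (E)-hept-5-enoate carrying a masked C7 aldehyde, acetylate and unmask to methyl (5S,6R)-5,6-diacetoxy-7-oxoheptanoate, run the same aldol/acetylation with 11, and separate the 6,7-syn product from the Felkin 7-epimer.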